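**Plan**

Locants used below: C1H2=C2–C3(=O)–O4–C5, then C6 (OAc), C7 (Me), C8–C10, C11 (Me, OH), C12=C13, C14, C15 (Me)/O16/C17 oxirane, C18, C19 (ring fusion, bonded to C2 and C5).
Retrosynthesis: (1) C15–C17 oxirane back to the E olefin; (2) the lactone ring is opened at C2–C3 and O4–C5, leaving CO2, a C2 alkenyl triflate and a cis-C5–C6 oxirane; (3) the macrocycle is cut at C12=C13 (ring-closing metathesis); (4) C19–C5 (aldol) divides an East imide from a West aldehyde; (5) C7–C8 (epoxide opening).
Enabling feature: C2 and the oxygen-bearing C5 sit 1,3 across C19, and C5/C6 carry syn vicinal oxygens, so a carboxylate born at C2 can open a C5–C6 oxirane 5-exo. This closes the five-membered lactone ring (C2, C3, O4, C5, C19) and uncovers the C6 hydroxyl.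
Forward order: East imide and West aldehyde, aldol union, C5–C6 oxirane, 14-membered ring, alkenyl triflate, lactone ring (key step), acetate, C15–C17 oxirane.
Stereochemistry: C11 from (S)-linalool; C6 and C7 from Sharpless epoxidation of (E)-crotyl alcohol (inversion at C7 on opening); C19 and C5 from an Evans syn aldol, C5 then being inverted twice (mesylate to oxirane to lactone); C15/C17 from a Shi epoxidation; the E olefins from carboalumination and from reversible metathesis.

Key step: step 20

Remark: (S)-(+)-linalool is taken to be commercially available in high enantiomeric purity.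

**Route**

Step 1
Reactants: 1 pent-1-en-4-yne
Product: 3 (E)-1-iodo-2-methylpenta-1,4-diene, via alkenylalane 2 (not isolated)
Conditions: Me3Al, Cp2ZrCl2 (cat.), CH2Cl2, 0 °C to rt; then I2, THF, −30 °C
Reagents that add atoms: trimethylaluminium C[Al](C)C; iodine II
Why: Negishi carboalumination adds Me–Al syn across the terminal alkyne with methyl on the internal carbon, and iodinolysis of the C–Al bond with retention fixes the E geometry of the future C15=C17 olefin while the remote vinyl group is left alone.

Step 2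
Reactants: 3 (E)-1-iodo-2-methylpenta-1,4-diene; 4 β-propiolactone
Product: 7 (E)-5-methylocta-4,7-dienoic acid, via alkenyllithium 5 (not isolated), via alkenylmagnesium bromide 6 (not isolated)
Conditions: t-BuLi (2 equiv), Et2O, −78 °C; MgBr2·OEt2; CuBr·SMe2 (cat.), 4, THF, −30 to 0 °C; aq. HCl
Reagents that add atoms: none
Why: Iodine–lithium exchange and transmetalation keep the olefin geometry, and the copper-catalysed Grignard opening of the β-lactone occurs by SN2 attack at the O-alkyl carbon, which gives the three-carbon-extended acid in one operation.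

Step 3
Reactants: 7 (E)-5-methylocta-4,7-dienoic acid; 8 (R)-4-benzyl-1,3-oxazolidin-2-one
Product: 10 (R)-4-benzyl-3-[(E)-5-methylocta-4,7-dienoyl]-1,3-oxazolidin-2-one, via mixed pivalic anhydride 9 (not isolated)
Conditions: PivCl, Et3N, THF, −20 °C; then LiCl, 8, rt
Reagents that add atoms: none
Why: Standard N-acylation of an Evans oxazolidinone through the mixed anhydride with LiCl activation, mild enough for the skipped diene.

Step 4
Reactants: 11 (E)-but-2-en-1-ol
Product: 12 [(2S,3S)-3-methyloxiran-2-yl]methanol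
Conditions: Ti(OiPr)4 (cat.), L-(+)-diethyl tartrate (cat.), t-BuOOH, 4 Å MS, CH2Cl2, −20 °C
Reagents that add atoms: tert-butyl hydroperoxide CC(C)(C)OO
Why: Sharpless asymmetric epoxidation of an E allylic alcohol, in which the L-(+)-tartrate–titanium complex delivers oxygen to the face that gives the (2S,3S) oxirane; this carries the future C6 oxygen stereocentre and sets up C7.

Step 5
Reactants: 12 [(2S,3S)-3-methyloxiran-2-yl]methanol
Product: 13 (2S,3S)-2-[(4-methoxybenzyloxy)methyl]-3-methyloxirane
Conditions: NaH, 4-methoxybenzyl chloride, Bu4NI (cat.), THF, 0 °C to rt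
Reagents that add atoms: 4-methoxybenzyl chloride COc1ccc(CCl)cc1
Why: Williamson etherification of the primary alkoxide with a reactive benzylic halide in aprotic medium should outrun Payne rearrangement and installs an oxidatively removable group on the C5 oxygen.

Step 6
Reactants: 14 (S)-linalool
Product: 15 (S)-linalool triethylsilyl ether
Conditions: TESOTf, 2,6-lutidine, CH2Cl2, −78 to 0 °C
Reagents that add atoms: triethylsilyl trifluoromethanesulfonate CC[Si](CC)(CC)OS(=O)(=O)C(F)(F)F
Why: Silyl triflate silylation of the hindered tertiary allylic alcohol at low temperature without ionisation; the C11 stereocentre is taken unchanged from the chiral pool.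

Step 7
Reactants: 15 (S)-linalool triethylsilyl ether
Product: 17 (S)-4-methyl-4-(triethylsilyloxy)hex-5-en-1-ol, via aldehyde 16 (not isolated)
Conditions: O3 (1 equiv, dye endpoint), pyridine, CH2Cl2/MeOH, −78 °C; then NaBH4, −78 to 0 °C
Reagents that add atoms: ozone [O-][O+]=O
Why: Chemoselective ozonolysis, since the electron-rich trisubstituted olefin reacts much faster than the monosubstituted vinyl group on the quaternary carbon, with borohydride work-up reducing the aldehyde to the primary alcohol.

Step 8
Reactants: 17 (S)-4-methyl-4-(triethylsilyloxy)hex-5-en-1-ol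
Product: 18 (S)-6-bromo-3-methyl-3-(triethylsilyloxy)hex-1-ene
Conditions: CBr4, PPh3, 2,6-lutidine, CH2Cl2, 0 °C
Reagents that add atoms: carbon tetrabromide BrC(Br)(Br)Br
Why: Appel bromination of the primary alcohol under buffered neutral conditions that spare the tertiary allylic silyl ether.

Step 9
Reactants: 18 (S)-6-bromo-3-methyl-3-(triethylsilyloxy)hex-1-ene; 13 (2S,3S)-2-[(4-methoxybenzyloxy)methyl]-3-methyloxirane
Product: 20 (2R,3S,7S)-1-(4-methoxybenzyloxy)-3,7-dimethyl-7-(triethylsilyloxy)non-8-en-2-ol, via Grignard reagent 19 (not isolated)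
Conditions: Mg, THF, rt; then CuI (10 mol%), 13, THF, −30 to 0 °C
Reagents that add atoms: none
Why: Copper-catalysed Grignard opening of the 2,3-epoxy ether by SN2 attack at the methyl-bearing oxirane carbon (less hindered and remote from the deactivating CH2OPMB arm) forms C7–C8 with inversion at C7 and gives the syn C6-hydroxyl/C7-methyl pair.

Step 10
Reactants: 20 (2R,3S,7S)-1-(4-methoxybenzyloxy)-3,7-dimethyl-7-(triethylsilyloxy)non-8-en-2-ol
Product: 21 2-O-tert-butyldimethylsilyl ether of 20
Conditions: TBSOTf, 2,6-lutidine, CH2Cl2, −78 °C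
Reagents that add atoms: tert-butyldimethylsilyl trifluoromethanesulfonate CC(C)(C)[Si](C)(C)OS(=O)(=O)C(F)(F)F
Why: Routine silylation of the secondary alcohol with a group that survives the following steps and falls to fluoride later.

Step 11
Reactants: 21 2-O-tert-butyldimethylsilyl ether of 20
Product: 22 (2R,3S,7S)-2-(tert-butyldimethylsilyloxy)-3,7-dimethyl-7-(triethylsilyloxy)non-8-en-1-ol
Conditions: DDQ, CH2Cl2/pH 7 buffer, 0 °C
Reagents that add atoms: none
Why: Oxidative cleavage of the p-methoxybenzyl ether by DDQ (single-electron oxidation, then hydrolysis of the oxocarbenium ion) leaves silyl ethers and olefins untouched.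

Step 12
Reactants: 22 (2R,3S,7S)-2-(tert-butyldimethylsilyloxy)-3,7-dimethyl-7-(triethylsilyloxy)non-8-en-1-ol
Product: 23 (2R,3S,7S)-2-(tert-butyldimethylsilyloxy)-3,7-dimethyl-7-(triethylsilyloxy)non-8-enal
Conditions: Dess–Martin periodinane, NaHCO3, CH2Cl2, 0 °C to rt
Reagents that add atoms: none
Why: Dess–Martin oxidation under bicarbonate buffer should give the α-silyloxy aldehyde without epimerisation at C6; it is used at once.

Step 13
Reactants: 10 (R)-4-benzyl-3-[(E)-5-methylocta-4,7-dienoyl]-1,3-oxazolidin-2-one; 23 (2R,3S,7S)-2-(tert-butyldimethylsilyloxy)-3,7-dimethyl-7-(triethylsilyloxy)non-8-enal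
Product: 25 syn-aldol imide (19R,5R,6R,7S,11S; C5–OH free), via boron enolate 24 (not isolated)
Conditions: Bu2BOTf, i-Pr2NEt, CH2Cl2, −78 to 0 °C; then 23, −78 to 0 °C; pH 7 buffer, MeOH, H2O2
Reagents that add atoms: none
Why: Evans syn aldol, in which the Z dibutylboron enolate reacts through a closed Zimmerman–Traxler chair and the (R)-benzyl auxiliary dictates the enolate face, setting C19 and C5 under reagent control that should override the weak intrinsic bias of the α-silyloxy aldehyde toward Z enolates.

Step 14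
Reactants: 25 syn-aldol imide
Product: 26 Weinreb amide (19R,5R,6R,7S,11S; C5–OH free)
Conditions: MeNH(OMe)·HCl, AlMe3, THF, −20 to 0 °C
Reagents that add atoms: N,O-dimethylhydroxylamine hydrochloride CNOC.Cl
Why: Aluminium amide transamination of the β-hydroxy imide, assisted by the free C5 hydroxyl, gives the Weinreb amide and returns the auxiliary.

Step 15
Reactants: 26 Weinreb amide
Product: 27 C5 methanesulfonate of 26
Conditions: MsCl, Et3N, CH2Cl2, −20 °C
Reagents that add atoms: methanesulfonyl chloride CS(=O)(=O)Cl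
Why: Mesylation of the only free hydroxyl under mild base at low temperature, where E1cB loss from the weakly acidic amide α-position is slow.

Step 16
Reactants: 27 C5 methanesulfonate of 26
Product: 29 open-chain cis-5,6-epoxy Weinreb amide (5S,6R,7S,11S,19R; C11–OH free), via hydroxy mesylate 28 (not isolated)
Conditions: Bu4NF (3 equiv), THF, 0 °C to rt
Reagents that add atoms: none
Why: Fluoride removes both silyl groups and the liberated C6 alkoxide displaces the adjacent mesylate by intramolecular SN2 (3-exo-tet), which inverts C5 and should give the cis oxirane faster than any β-elimination.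

Step 17
Reactants: 29 open-chain cis-5,6-epoxy Weinreb amide
Product: 30 (12E)-macrocyclic epoxy Weinreb amide (5S,6R,7S,11S,19R)
Conditions: second-generation Grubbs catalyst RuCl2(=CHPh)(H2IMes)(PCy3) (10 mol%), CH2Cl2 (1 mM), 40 °C
Reagents that add atoms: none
Why: Ring-closing olefin metathesis of the two terminal vinyl groups (the free tertiary allylic hydroxyl assists and the trisubstituted olefin is inert) forms the 14-membered ring, and reversible metathesis should funnel the product to the less strained E C12=C13 olefin.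

Step 18
Reactants: 30 (12E)-macrocyclic epoxy Weinreb amide
Product: 31 macrocyclic epoxy methyl ketone (5S,6R,7S,11S,19R)
Conditions: MeMgCl (3 equiv), THF, −78 to −20 °C
Reagents that add atoms: methylmagnesium chloride C[Mg]Cl
Why: Weinreb ketone synthesis, in which the chelated tetrahedral adduct prevents over-addition and keeps the carbonyl masked from enolisation until work-up, while the chloride Grignard at low temperature should spare the oxirane.

Step 19
Reactants: 31 macrocyclic epoxy methyl ketone
Product: 33 macrocyclic alkenyl triflate (C2(OTf)=C1H2 on C19; 5S,6R,7S,11S,19R), via dipotassium enolate 32 (not isolated)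
Conditions: KN(SiMe3)2 (2.2 equiv), THF, −78 °C; then PhNTf2, −78 to −40 °C
Reagents that add atoms: N-phenylbis(trifluoromethanesulfonimide) O=S(=O)(N(c1ccccc1)S(=O)(=O)C(F)(F)F)C(F)(F)F
Why: Kinetic deprotonation at the unhindered methyl group and O-triflation of the enolate give the 1,1-disubstituted alkenyl triflate, while the hindered tertiary alkoxide should not react with the mild triflimide at −78 °C and C19–H, whose removal would open the oxirane, is not touched.

Step 20
Reactants: 33 macrocyclic alkenyl triflate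
Product: 35 hydroxy methylene lactone (5R,6R,7S,11S,19S; C6–OH and C11–OH free), via manganese carboxylate 34 (not isolated)
Conditions: CoI2(2,9-dimethyl-1,10-phenanthroline) (10 mol%), Mn powder (3 equiv), CO2 (1 atm), DMA, rt; then 45 °C; aq. NH4Cl
Reagents that add atoms: carbon dioxide O=C=O
Why: Manganese reduces the divalent cobalt precatalyst to a low-valent species that inserts into the alkenyl C–OTf bond, CO2 inserts into the alkenyl–cobalt bond (new C2–C3 bond), and the released manganese carboxylate 34 attacks C5 of the neighbouring cis-oxirane with its oxygen (new O4–C5 bond). The closest known reaction types are the cobalt-catalysed reductive carboxylation of alkenyl triflates with CO2 and the lactonisation of γ,δ-epoxy carboxylates, run here as one cascade in one flask. The five-membered lactone ring (C2, C3, O4, C5, C19) closes in the 5-exo-tet mode with the oxirane C5–O bond as the leaving bond. C5 is set by SN2 inversion, which turns the (5S) oxirane carbon into the (5R) lactone carbon cis to H19, while C6 keeps its oxygen with retention and C19 is untouched. The step needs 5-exo attack at C5 in preference to 6-endo attack at C6, which the geometry of a carboxylate held three atoms from C5 should secure since both oxirane carbons are secondary and no electronic bias opposes it. It also needs chemoselectivity for the alkenyl triflate over the two isolated olefins, the tertiary alcohol and the oxirane, which the mild reductant under CO2 should tolerate.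

Step 21
Reactants: 35 hydroxy methylene lactone
Product: 36 C6 acetate of 35
Conditions: Ac2O, pyridine, DMAP (cat.), CH2Cl2, 0 °C
Reagents that add atoms: acetic anhydride CC(=O)OC(C)=O
Why: Acylation of the secondary C6 hydroxyl; the tertiary allylic C11 hydroxyl is too hindered to be acetylated under these conditions.

Step 22
Reactants: 36 C6 acetate of 35
Product: 37 CNP0202356.4
Conditions: D-fructose-derived Shi ketone (30 mol%), KHSO5 (as Oxone), K2CO3, Bu4NHSO4, MeCN/dimethoxymethane/aq. Na2B4O7 buffer (pH 10.5), 0 °C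
Reagents that add atoms: potassium peroxymonosulfate [K+].[O-]S(=O)(=O)OO
Why: Shi epoxidation, in which the chiral dioxirane reacts fastest with the electron-rich trisubstituted E olefin through a spiro transition state and the D-fructose-derived ketone should deliver oxygen to the face giving the (15R,17R) oxirane, while the C12=C13 olefin (deactivated by the allylic C–O bond and shielded by the quaternary centre) and the electron-poor methylene lactone are left.

**Compound list**

1 | pent-1-en-4-yne | C#CCC=C | starting material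
2 | (E)-dimethyl(2-methylpenta-1,4-dien-1-yl)alane | C[Al](C)/C=C(C)/CC=C | intermediate
3 | (E)-1-iodo-2-methylpenta-1,4-diene | I/C=C(C)/CC=C | intermediate
4 | β-propiolactone (oxetan-2-one) | O=C1CCO1 | starting material
5 | (E)-(2-methylpenta-1,4-dien-1-yl)lithium | [Li]/C=C(C)/CC=C | intermediate
6 | (E)-(2-methylpenta-1,4-dien-1-yl)magnesium bromide | Br[Mg]/C=C(C)/CC=C | intermediate
7 | (E)-5-methylocta-4,7-dienoic acid | OC(=O)CC/C=C(C)/CC=C | intermediate
8 | (R)-4-benzyl-1,3-oxazolidin-2-one | O=C1OC[C@@H](Cc2ccccc2)N1 | starting material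
9 | (E)-5-methylocta-4,7-dienoic pivalic anhydride | CC(C)(C)C(=O)OC(=O)CC/C=C(C)/CC=C | intermediate
10 | (R)-4-benzyl-3-[(E)-5-methylocta-4,7-dienoyl]-1,3-oxazolidin-2-one | O=C(CC/C=C(C)/CC=C)N1C(=O)OC[C@H]1Cc1ccccc1 | intermediate
11 | (E)-but-2-en-1-ol | C/C=C/CO | starting material
12 | [(2S,3S)-3-methyloxiran-2-yl]methanol | C[C@@H]1O[C@H]1CO | intermediate
13 | (2S,3S)-2-[(4-methoxybenzyloxy)methyl]-3-methyloxirane | C[C@@H]1O[C@H]1COCc1ccc(OC)cc1 | intermediate
14 | (S)-linalool, (3S)-3,7-dimethylocta-1,6-dien-3-ol | CC(C)=CCC[C@](C)(O)C=C | starting material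
15 | (3S)-3,7-dimethyl-3-(triethylsilyloxy)octa-1,6-diene | CC(C)=CCC[C@](C)(O[Si](CC)(CC)CC)C=C | intermediate
16 | (S)-4-methyl-4-(triethylsilyloxy)hex-5-enal | O=CCC[C@](C)(O[Si](CC)(CC)CC)C=C | intermediate
17 | (S)-4-methyl-4-(triethylsilyloxy)hex-5-en-1-ol | OCCC[C@](C)(O[Si](CC)(CC)CC)C=C | intermediate
18 | (S)-6-bromo-3-methyl-3-(triethylsilyloxy)hex-1-ene | BrCCC[C@](C)(O[Si](CC)(CC)CC)C=C | intermediate
19 | [(S)-4-methyl-4-(triethylsilyloxy)hex-5-en-1-yl]magnesium bromide | Br[Mg]CCC[C@](C)(O[Si](CC)(CC)CC)C=C | intermediate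
20 | (2R,3S,7S)-1-(4-methoxybenzyloxy)-3,7-dimethyl-7-(triethylsilyloxy)non-8-en-2-ol | COc1ccc(COC[C@H](O)[C@@H](C)CCC[C@](C)(O[Si](CC)(CC)CC)C=C)cc1 | intermediate
21 | (2R,3S,7S)-2-(tert-butyldimethylsilyloxy)-1-(4-methoxybenzyloxy)-3,7-dimethyl-7-(triethylsilyloxy)non-8-ene | COc1ccc(COC[C@H](O[Si](C)(C)C(C)(C)C)[C@@H](C)CCC[C@](C)(O[Si](CC)(CC)CC)C=C)cc1 | intermediate
22 | (2R,3S,7S)-2-(tert-butyldimethylsilyloxy)-3,7-dimethyl-7-(triethylsilyloxy)non-8-en-1-ol | OC[C@H](O[Si](C)(C)C(C)(C)C)[C@@H](C)CCC[C@](C)(O[Si](CC)(CC)CC)C=C | intermediate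
23 | (2R,3S,7S)-2-(tert-butyldimethylsilyloxy)-3,7-dimethyl-7-(triethylsilyloxy)non-8-enal | O=C[C@H](O[Si](C)(C)C(C)(C)C)[C@@H](C)CCC[C@](C)(O[Si](CC)(CC)CC)C=C | intermediate
24 | (Z)-O-dibutylboryl enolate of imide 10 | CCCCB(CCCC)O/C(=C\C/C=C(C)/CC=C)N1C(=O)OC[C@H]1Cc1ccccc1 | intermediate
25 | (R)-4-benzyl-3-[(2R,3R,4R,5S,9S)-4-(tert-butyldimethylsilyloxy)-3-hydroxy-5,9-dimethyl-2-[(E)-3-methylhexa-2,5-dien-1-yl]-9-(triethylsilyloxy)undec-10-enoyl]-1,3-oxazolidin-2-one | O=C([C@H](C/C=C(C)/CC=C)[C@@H](O)[C@H](O[Si](C)(C)C(C)(C)C)[C@@H](C)CCC[C@](C)(O[Si](CC)(CC)CC)C=C)N1C(=O)OC[C@H]1Cc1ccccc1 | intermediate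
26 | (2R,3R,4R,5S,9S)-4-(tert-butyldimethylsilyloxy)-3-hydroxy-N-methoxy-N,5,9-trimethyl-2-[(E)-3-methylhexa-2,5-dien-1-yl]-9-(triethylsilyloxy)undec-10-enamide | CON(C)C(=O)[C@H](C/C=C(C)/CC=C)[C@@H](O)[C@H](O[Si](C)(C)C(C)(C)C)[C@@H](C)CCC[C@](C)(O[Si](CC)(CC)CC)C=C | intermediate
27 | 3-O-methanesulfonate of 26 (C5 mesylate) | CON(C)C(=O)[C@H](C/C=C(C)/CC=C)[C@@H](OS(C)(=O)=O)[C@H](O[Si](C)(C)C(C)(C)C)[C@@H](C)CCC[C@](C)(O[Si](CC)(CC)CC)C=C | intermediate
28 | (2R,3R,4R,5S,9S)-4,9-dihydroxy-3-(methanesulfonyloxy)-N-methoxy-N,5,9-trimethyl-2-[(E)-3-methylhexa-2,5-dien-1-yl]undec-10-enamide | CON(C)C(=O)[C@H](C/C=C(C)/CC=C)[C@@H](OS(C)(=O)=O)[C@H](O)[C@@H](C)CCC[C@](C)(O)C=C | intermediate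
29 | (2R,4E)-2-[(2S,3R)-3-[(2S,6S)-6-hydroxy-6-methyloct-7-en-2-yl]oxiran-2-yl]-N-methoxy-N,5-dimethylocta-4,7-dienamide | CON(C)C(=O)[C@H](C/C=C(C)/CC=C)[C@@H]1O[C@@H]1[C@@H](C)CCC[C@](C)(O)C=C | intermediate
30 | macrocyclic Weinreb amide: 14-membered carbocycle C5–C15/C17–C19 with cis-5,6-oxirane (5S,6R), 7S-methyl, (11S)-11-hydroxy-11-methyl, 12E and 15E olefins, 15-methyl; C19 (R) bears C(=O)N(OMe)Me | CON(C)C(=O)[C@@H]1C/C=C(C)/C/C=C/[C@@](C)(O)CCC[C@H](C)[C@H]2O[C@@H]12 | intermediate
31 | macrocyclic methyl ketone: as 30 with acetyl on C19 (5S,6R,7S,11S,19R) | CC(=O)[C@@H]1C/C=C(C)/C/C=C/[C@@](C)(O)CCC[C@H](C)[C@H]2O[C@@H]12 | intermediate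
32 | dipotassium salt of 31 (C1 enolate and C11 alkoxide) | [K+].[K+].C=C([O-])[C@@H]1C/C=C(C)/C/C=C/[C@@](C)([O-])CCC[C@H](C)[C@H]2O[C@@H]12 | intermediate
33 | macrocyclic alkenyl triflate: as 30 with C2(OTf)=C1H2 on C19 (5S,6R,7S,11S,19R) | C=C(OS(=O)(=O)C(F)(F)F)[C@@H]1C/C=C(C)/C/C=C/[C@@](C)(O)CCC[C@H](C)[C@H]2O[C@@H]12 | intermediate
34 | 2-substituted acrylic acid: as 30 with C2(=C1H2)–C3O2H on C19 (5S,6R,7S,11S,19S); present in the flask as its manganese carboxylate, written as the acid | C=C(C(=O)O)[C@@H]1C/C=C(C)/C/C=C/[C@@](C)(O)CCC[C@H](C)[C@H]2O[C@@H]12 | intermediate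
35 | (5R,6R,7S,11S,19S,12E,15E)-6,11-dihydroxy cis-fused α-methylene-γ-butyrolactone on the 14-membered ring (6-O-deacetyl-15,17-deoxy target) | C=C1C(=O)O[C@H]2[C@H](O)[C@@H](C)CCC[C@](C)(O)/C=C/C/C(C)=C/C[C@@H]12 | intermediate
36 | 6-O-acetate of 35 (15,17-deoxy target) | C=C1C(=O)O[C@H]2[C@H](OC(C)=O)[C@@H](C)CCC[C@](C)(O)/C=C/C/C(C)=C/C[C@@H]12 | intermediate
37 | CNP0202356.4 (5R,6R,7S,11S,15R,17R,19S,12E) | C=C1C(=O)O[C@H]2[C@H](OC(C)=O)[C@@H](C)CCC[C@](C)(O)/C=C/C[C@@]3(C)O[C@@H]3C[C@@H]12 | target

**Summary**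

Total step count: 22. Longest linear sequence: 17 steps (steps 6–12, then 13–22).

Steps most likely to fail:

Step 20 (carboxylative lactonisation). What may go wrong: reductive or iodide-mediated opening of the oxirane by the low-valent cobalt system, protodetriflation outrunning CO2 capture, or a carboxylate that does not close the ring. Fallback, from 33 back to 35: palladium-catalysed methoxycarbonylation of the alkenyl triflate (Pd(OAc)2, dppp, CO 1 atm, Et3N, MeOH/DMF, 50 °C) should give the methyl acrylate ester F1. Saponification (LiOH, THF/H2O, 0 °C) and acidification to pH 4 with citric acid should then give the epoxy acid 34, which closes 5-exo to 35. The C2–C3 bond then comes from CO and O4 from hydroxide, in two separate routine events.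

Step 17 (ring-closing metathesis). What may go wrong: slow closure onto the hindered vinyl carbinol terminus leading to oligomerisation, or poor E/Z control in the flexible open chain. Fallback, from 29 back to 35: the order of ring formation is inverted. MeMgCl (THF, −78 °C) on 29 should give the open-chain epoxy methyl ketone F2, KN(SiMe3)2/PhNTf2 the open-chain alkenyl triflate F3, and the conditions of step 20 the open-chain hydroxy methylene lactone F4. Ring-closing metathesis of F4 (second-generation Hoveyda–Grubbs catalyst RuCl2(=CH-C6H4-2-OiPr)(H2IMes), toluene, 1 mM, 80 °C) then closes the macrocycle to 35, with the cis-disubstituted lactone as a rigid turn element and without the Lewis-basic amide.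

Step 22 (Shi epoxidation). What may go wrong: poor facial selectivity if the conformational bias of the macrocycle opposes the catalyst, or competing oxidation of the C12=C13 olefin. Fallback, from 29 back to 37: the epoxidation is moved to the open chain, where the trisubstituted olefin is the only electron-rich one and no ring bias exists. The conditions of step 22 applied to 29 should give the bis-epoxy Weinreb amide F5. Then, as in steps 17–20, ring-closing metathesis should give the macrocyclic bis-epoxy amide F6, MeMgCl the bis-epoxy methyl ketone F7 and enol triflation the bis-epoxy alkenyl triflate F8. Carboxylative lactonisation should give the 6-O-deacetyl target F9, since 5-exo opening of the C5–C6 oxirane is expected to outrun 6-exo attack at C17. Acetylation as in step 21 gives 37.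

Further compounds
F1 | step 20 | methyl ester of acid 34 (methyl 2-substituted acrylate on the macrocycle of 33) | C=C(C(=O)OC)[C@@H]1C/C=C(C)/C/C=C/[C@@](C)(O)CCC[C@H](C)[C@H]2O[C@@H]12
F2 | step 17 | open-chain epoxy methyl ketone (29 with acetyl in place of the Weinreb amide) | CC(=O)[C@H](C/C=C(C)/CC=C)[C@@H]1O[C@@H]1[C@@H](C)CCC[C@](C)(O)C=C
F3 | step 17 | open-chain epoxy alkenyl triflate (kinetic enol triflate of F2) | C=C(OS(=O)(=O)C(F)(F)F)[C@H](C/C=C(C)/CC=C)[C@@H]1O[C@@H]1[C@@H](C)CCC[C@](C)(O)C=C
F4 | step 17 | open-chain hydroxy α-methylene-γ-butyrolactone (seco form of 35 with two terminal vinyl groups) | C=C1C(=O)O[C@@H]([C@H](O)[C@@H](C)CCC[C@](C)(O)C=C)[C@H]1C/C=C(C)/CC=C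
F5 | step 22 | open-chain bis-epoxy Weinreb amide (29 with (15R,17R)-oxirane) | CON(C)C(=O)[C@H](C[C@H]1O[C@]1(C)CC=C)[C@@H]2O[C@@H]2[C@@H](C)CCC[C@](C)(O)C=C
F6 | step 22 | macrocyclic bis-epoxy Weinreb amide (30 with (15R,17R)-oxirane) | CON(C)C(=O)[C@@H]1C[C@H]3O[C@]3(C)C/C=C/[C@@](C)(O)CCC[C@H](C)[C@H]2O[C@@H]12
F7 | step 22 | macrocyclic bis-epoxy methyl ketone (31 with (15R,17R)-oxirane) | CC(=O)[C@@H]1C[C@H]3O[C@]3(C)C/C=C/[C@@](C)(O)CCC[C@H](C)[C@H]2O[C@@H]12
F8 | step 22 | macrocyclic bis-epoxy alkenyl triflate (33 with (15R,17R)-oxirane) | C=C(OS(=O)(=O)C(F)(F)F)[C@@H]1C[C@H]3O[C@]3(C)C/C=C/[C@@](C)(O)CCC[C@H](C)[C@H]2O[C@@H]12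
F9 | step 22 | 6-O-deacetyl target (35 with (15R,17R)-oxirane) | C=C1C(=O)O[C@H]2[C@H](O)[C@@H](C)CCC[C@](C)(O)/C=C/C[C@@]3(C)O[C@@H]3C[C@@H]12
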